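## Structural features

The target (C26H30O8) is an achiral, methylene-bridged pair of acylphloroglucinol units. Ring A is a dearomatised 2-propanoyl-4,4-dimethylcyclohexane-1,3,5-trione (an acylfilicinic acid, drawn as its 3,5-dihydroxy-dienone tautomer), and ring B is a fully substituted phloroglucinol nucleus fused to a 2,2-dimethyl-2H-pyran (ring C), that is, a 5,7-dihydroxy-8-propanoyl-2,2-dimethylchromene. A single CH2 joins C6 of ring A to C6 of the chromene, the arene carbon between the two free phenols. There is no stereocentre; the only stereochemical element is the cis C3=C4 olefin locked in ring C. The fragile parts are the electron-rich styrenyl-ether olefin of ring C (acid, electrophiles, hydrogenation), the strongly acidic and chelating β-triketone enol of ring A, and the bridge itself, which can be exchanged between partners under acid or base. The real difficulty is regiochemical: of the three oxygens of ring B, exactly the one beside the propionyl-bearing carbon (O1 on C8a) must enter the pyran while C6 stays free for the bridge; next come the hetero-selective bridging and the gem-dimethyl carbon C4 of ring A. The key step uses the atom sequence O1–C2–C3=C4–C4a–C8a of ring C, which is the connectivity of a coumarin lactone with C2 at the carboxyl oxidation level, so both methyl groups on C2 can be delivered as carbon nucleophiles to a lactone carbonyl whose oxygen and arene carbon are already fixed.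

## Logic of the disconnections

**17 to 12 and 15.** The bond between the bridging methylene and C6 of ring B is cut first. It is the only bond joining two halves of equal size, 12 has exactly one unsubstituted arene carbon, and the methylene can be stored on the ring A half as 15, which releases the acceptor 16 on warming. The gain is full convergence. The forward step must create the electrophile only on the ring A half, in a neutral medium that neither exchanges the bridge nor attacks the chromene olefin.

**15 to 14.** The C6–CH2N bond is cut (retro-Mannich). This keeps the unstable 16 in a storable form and uses the single ring CH of 14. The forward step only needs mono-aminomethylation.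

**14 to 13.** Both C4–CH3 bonds are cut, which re-aromatises ring A to purchasable 13. The forward step must place the second methyl on the carbon that already carries the first (dearomatisation), not on the other ring carbon or on oxygen.

**12 to 10 (through 11).** The two phenols are re-capped as acetal ethers (11) and the O1–C2 bond of ring C is cut, giving the open Z-allylic tertiary alcohol 10 with one free phenol beside the side chain. The cut turns the pyran into a carbinol that an organometallic addition can deliver. The forward ring closure must come before acetal cleavage, so that only one oxygen is free to close, and the acid must be mild enough for the chromene.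

**10 to 6 and 7 (through 8 and 9), the key disconnection.** Both C–CH3 bonds at the carbinol carbon are cut and that carbon is reconnected to the phenol oxygen as a lactone carbonyl. Each of the two bonds comes from one equivalent of 7. The lactone ring settles in advance which oxygen and which arene carbon ring C spans, guarantees the cis olefin, and lets two skeletal bonds come from the simplest carbon nucleophile. The forward step must prefer the lactone over the propionyl ketone (masked as 8), add 1,2 and not 1,4, and carry the intermediate 9 through the second addition.

**6 to 5.** The two acetal O–CH2 bonds are cut. Both phenols have to be neutral ethers in the key step, because a phenoxide at O5 or O7 would be conjugated with the lactone carbonyl and deactivate it, and O5 has to stay blocked during ring closure. The forward step must also etherify the hydrogen-bonded 7-OH.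

**5 to 3 and 4.** The C8–acyl bond is cut (retro-Friedel–Crafts). The forward step must acylate C8, beside the ring oxygen, and not C6, and must stop after one acylation.

**3 to 1 and 2.** The lactone O–C(=O) bond and the C4–C4a bond are cut. The threefold symmetry of 1 removes any regiochemical question; the forward annulation only has to stop after one ring.

## Other disconnections considered

Alternative 1: Ring B itself is taken apart: two arene bonds are cut, leaving the four-carbon cyclobutenone A1 (3-ethoxy-4-prenylcyclobut-2-enone) and the two-carbon ynol ether A2 (ethoxyethyne). Forward, heating A1 with A2 should set off the Danheiser benzannulation (4π opening to a vinylketene, [2+2] addition of A2, 4π opening, 6π closure, tautomerisation) and give the phenol A3 (3,5-diethoxy-2-prenylphenol).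
- In favour: one operation builds the arene with three chemically different oxygens, the only free hydroxyl lying beside the prenyl carbon, so a later dehydrogenative closure of the ortho-prenylphenol could involve one oxygen only. On oxygen differentiation it is the equal of the chosen plan.
- Against: ring B is available cheaply as symmetrical 1, so building it de novo buys no skeleton. A1 needs its own ketene–ynol ether cycloaddition, A2 is volatile and costly, and the vinylketene carries a tethered trisubstituted olefin open to intramolecular [2+2] addition. The two ethyl ethers would finally have to be cleaved with boron trihalides or thiolates, which the chromene olefin and the triketone would hardly tolerate.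
- The propionyl group would still have to go to one of two open arene carbons, the same question that step 2 of the chosen plan faces, so nothing is gained there.
- Comparison: a pericyclic cascade is as dependable in type as the ionic additions of the chosen plan, but the sequence is longer (A1, annulation, pyran closure, acylation, two de-ethylations, ring A, bridging) and its end game is harsher.

Alternative 2: The cut lies inside ring A, between the acyl-bearing carbon and the carbonyl carbon next to CMe2, and leads to the open-chain triketo ester A4 that already carries the chromenylmethyl arm. Forward, NaH or NaOMe forms the carbanion of the β-diketone CH2, which attacks the methyl ester (Dieckmann closure to a six-membered ring) and gives A5, the bis-MOM ether of 17 without the arene propionyl group.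
- In favour: the gem-dimethyl carbon, the acyl position and the bridge on ring A are all fixed by chain assembly, so neither the dearomative methylation of step 6 nor the hetero-selective bridging of step 8 is needed. In these two respects it is better than the chosen plan, and the stabilised triketone anion gives a clear driving force.
- Against: A4 is a tetracarbonyl chain with a benzylic arm on an enolisable carbon. Its assembly calls for alkylation with an unstable chromenylmethyl electrophile and several polyanion acylations, and O-cyclisation, aldol closure and retro-Claisen cleavage compete with the wanted closure.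
- After closure the arene propionyl is still missing. Acylating A5 would be regiochemically unambiguous, since only one arene carbon is free (an equal or better point), but chemoselectively poor in the presence of MOM ethers, the chromene olefin and two acylable enol oxygens.
- Comparison: the alternative does not answer which oxygen carries the pyran, so a regiodefined chromene would be needed anyway, and the step count is clearly higher.

Alternative 3: The pyran is removed by cutting the C4–C4a and O1–C2 bonds, leading to the aryl 1,1-dimethylpropargyl ether A6. Forward, heating A6 should trigger a [3,3] shift to the free ortho carbon, enolisation, a 1,5-hydrogen shift and oxa-6π closure, giving A7, which is the same compound as 12.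
- In favour: the cascade is neutral and thermal, needs no organometallic reagent and no ketone masking, tolerates free phenols, and would reach 12 from 13 in two operations instead of five. In step economy and functional-group tolerance it is better than the chosen plan.
- As in the chosen plan, the oxygen that starts in the ether ends in the pyran, and from an ortho oxygen only one ortho carbon is free.
- Against: everything depends on which oxygen of 13 is etherified. The required one is a hydrogen-bonded, hindered ortho oxygen, whereas the para oxygen is the most acidic and accessible, and the tertiary propargylic electrophile is sluggish. Etherification at the para oxygen would lead through the same cascade to the regioisomer A8, with the acyl group between the two hydroxyls.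
- Comparison: correcting this with a protecting group on the para oxygen adds steps and removes most of the advantage. The chosen plan settles the oxygen before ring C exists, at the price of three more steps and one chemoselective organometallic step.

Key step: step 4

**Remark on the structures.** Compounds 6 and 10 map atom by atom onto ring B and ring C of the target (lactone oxygen on the carbon beside the acyl carbon, ethers on O5 and O7, free C6, Z olefin), so neither skeleton needs changing. The precursor design carries two requirements: both phenol ethers are electronically necessary for the key step, and the O5 ether must survive until ring C is closed. The key step consumes two equivalents of 7, one for each new C–CH3 bond, and a further portion is used as excess.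

**Assumption.** 1-(2,4,6-Trihydroxyphenyl)propan-1-one (13, flopropione) is taken as purchasable; otherwise it is one Friedel–Crafts step from 1 and 4.

## Route

Step 1
Reactants: 1 phloroglucinol (benzene-1,3,5-triol); 2 ethyl propiolate (ethyl prop-2-ynoate)
Product: 3 5,7-dihydroxy-2H-chromen-2-one
Conditions: ZnCl2 (anhydrous), neat, 95 °C
Reagents that add atoms: none
Why: Pechmann-type condensation: ZnCl2 promotes conjugate arylation of the alkynoate by the very electron-rich arene, followed by lactonisation with loss of ethanol; the symmetry of 1 leaves no regiochemical choice and the deactivating lactone discourages a second annulation.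

Step 2
Reactants: 3 5,7-dihydroxy-2H-chromen-2-one; 4 propionyl chloride (propanoyl chloride)
Product: 5 5,7-dihydroxy-8-propanoyl-2H-chromen-2-one
Conditions: AlCl3, PhNO2/ClCH2CH2Cl, 75 °C; aq HCl work-up
Reagents that add atoms: none
Why: Friedel–Crafts acylation: in 5,7-dihydroxycoumarins C8 (ortho to O7, para to O5, beside the ring oxygen) is the usual site of C-acylation, as known in the 4-alkyl series, and the product is held as an aluminium chelate of the 7-O/8-acyl pair, which should slow a second acylation at C6. One equivalent of 4 is used.

Step 3
Reactants: 5 5,7-dihydroxy-8-propanoyl-2H-chromen-2-one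
Product: 6 5,7-bis(methoxymethoxy)-8-propanoyl-2H-chromen-2-one
Conditions: NaH, MOMCl, DMF, 0 °C to rt
Reagents that add atoms: chloromethyl methyl ether, COCCl
Why: Williamson-type ether formation on the bis-phenoxide; NaH is chosen because the 7-OH is hydrogen-bonded to the new ketone and reacts slowly with amine bases. Both phenols are capped so that no phenoxide can deactivate the lactone in step 4 and so that O5 stays blocked during ring closure in step 5.

Step 4
Reactants: 6 5,7-bis(methoxymethoxy)-8-propanoyl-2H-chromen-2-one; 7 methyllithium
Product: 10 1-[2-hydroxy-3-[(1Z)-3-hydroxy-3-methylbut-1-en-1-yl]-4,6-bis(methoxymethoxy)phenyl]propan-1-one, via lithium enolate 8 (not isolated), via (Z)-enone phenoxide 9 (not isolated)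
Conditions: LiN(SiMe3)2 (1.1 equiv), THF, −78 °C; then MeLi/CeCl3 (3.5 equiv each, premixed in THF at −78 °C), −78 to −40 °C; sat. aq NH4Cl
Reagents that add atoms: methyllithium (second equivalent), [Li]C
Why: LiN(SiMe3)2 first converts the aryl ethyl ketone, the only readily enolisable site, into lithium enolate 8, which is no longer an electrophile and is further shielded by its two ortho substituents. A first equivalent of 7, used as the oxophilic and weakly basic MeCeCl2, then attacks the lactone carbonyl of 8, and the tetrahedral intermediate collapses by expelling the aryloxide to give the Z-configured methyl enone 9 as its phenoxide. A second equivalent of 7, again as MeCeCl2, adds 1,2 to this ketone and forms the second C–CH3 bond, and cold NH4Cl quench releases the tertiary allylic alcohol 10 and returns the propionyl ketone from its enolate. The closest known reaction type is the twofold methyl Grignard or methyllithium addition to coumarins used to make 2,2-dimethyl-2H-chromenes, combined with the established masking of a ketone as its enolate during an organometallic addition elsewhere in the molecule. No ring is closed and no stereocentre is created; the Z olefin is the former C3=C4 bond of the lactone ring and is not touched. The step needs lactone-over-ketone selectivity (secured by prior enolisation and the di-ortho flanking), 1,2- over 1,4-addition (secured by MeCeCl2 and by the peri 5-OMOM group screening C4), and a lactone that stays electrophilic (secured by capping both phenols as ethers, since a phenoxide at O5 or O7 would act as a vinylogous carboxylate). A non-acidic work-up keeps 10 from closing early, although closure at this point would be harmless.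

Step 5
Reactants: 10 1-[2-hydroxy-3-[(1Z)-3-hydroxy-3-methylbut-1-en-1-yl]-4,6-bis(methoxymethoxy)phenyl]propan-1-one
Product: 12 1-(5,7-dihydroxy-2,2-dimethyl-2H-chromen-8-yl)propan-1-one, via chromene bis-MOM ether 11 (not isolated)
Conditions: PPTS (10 mol %), CH2Cl2, rt; then solvent switch to MeOH, 1 M HCl, 40 °C
Reagents that add atoms: none
Why: Acid-catalysed cyclodehydration: ionisation of the tertiary allylic alcohol gives a delocalised cation that is trapped by the adjacent free phenol (the former lactone oxygen) in a six-membered C–O closure to the 2,2-dimethyl-2H-pyran; O5 is still an ether at this stage, so only one mode of closure is open. Once 10 is consumed, methanolic HCl should remove both MOM groups by transacetalisation, a mild cleavage that electron-rich 2,2-dimethylchromenes are known to tolerate.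

Step 6
Reactants: 13 1-(2,4,6-trihydroxyphenyl)propan-1-one
Product: 14 3,5-dihydroxy-4,4-dimethyl-2-propanoylcyclohexa-2,5-dien-1-one
Conditions: NaOMe, MeI (2 equiv), MeOH, 0 °C to rt
Reagents that add atoms: iodomethane, CI
Why: Dearomative double C-methylation of the acylphloroglucinol polyanion, the classical entry to acylfilicinic acids: after the first C-methylation a second methyl enters at the same carbon and gives the gem-dimethyl trione, whose delocalised vinylogous-acid anion is alkylated further only slowly. The amount of MeI is limited, and 14 should be separable from under- and over-methylated material through its acidity and by chromatography.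

Step 7
Reactants: 14 3,5-dihydroxy-4,4-dimethyl-2-propanoylcyclohexa-2,5-dien-1-one
Product: 15 6-[(dimethylamino)methyl]-3,5-dihydroxy-4,4-dimethyl-2-propanoylcyclohexa-2,5-dien-1-one
Conditions: 37% aq CH2O, 40% aq Me2NH, EtOH, 0 °C to rt
Reagents that add atoms: formaldehyde, C=O; dimethylamine, CNC
Why: Mannich reaction at the single remaining ring CH of the β-triketone; the product is a zwitterion that should crystallise from ethanol and has no further nucleophilic carbon.

Step 8
Reactants: 12 1-(5,7-dihydroxy-2,2-dimethyl-2H-chromen-8-yl)propan-1-one; 15 6-[(dimethylamino)methyl]-3,5-dihydroxy-4,4-dimethyl-2-propanoylcyclohexa-2,5-dien-1-one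
Product: 17 6-[(5,7-dihydroxy-2,2-dimethyl-8-propanoyl-2H-chromen-6-yl)methyl]-3,5-dihydroxy-4,4-dimethyl-2-propanoylcyclohexa-2,5-dien-1-one, via methylene trione 16 (not isolated)
Conditions: 1,4-dioxane, 80 °C, argon sweep
Reagents that add atoms: none
Why: Mannich-base alkylation (elimination then Michael addition): on warming, 15 loses dimethylamine to give methylene trione 16, a strong acceptor that is captured by C6 of 12, the only unsubstituted arene carbon and flanked by two hydroxyls; tautomerisation restores the arene and the triketone enol. The electrophile can arise only from the ring A half and the nucleophile only from the ring B half, so the heterodimer is the only direct product, and the neutral medium spares the chromene.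

## Compound list

1 | phloroglucinol (benzene-1,3,5-triol) | Oc1cc(O)cc(O)c1 | starting material
2 | ethyl propiolate (ethyl prop-2-ynoate) | CCOC(=O)C#C | starting material
3 | 5,7-dihydroxy-2H-chromen-2-one | O=C1C=Cc2c(O)cc(O)cc2O1 | intermediate
4 | propionyl chloride (propanoyl chloride) | CCC(=O)Cl | starting material
5 | 5,7-dihydroxy-8-propanoyl-2H-chromen-2-one | CCC(=O)c1c(O)cc(O)c2C=CC(=O)Oc12 | intermediate
6 | 5,7-bis(methoxymethoxy)-8-propanoyl-2H-chromen-2-one | COCOc1cc(OCOC)c2C=CC(=O)Oc2c1C(=O)CC | intermediate
7 | methyllithium | [Li]C | starting material
8 | lithium (1Z)-1-[5,7-bis(methoxymethoxy)-2-oxo-2H-chromen-8-yl]prop-1-en-1-olate (not isolated) | C/C=C(\O[Li])c1c(OCOC)cc(OCOC)c2C=CC(=O)Oc12 | intermediate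
9 | 1-[2-hydroxy-4,6-bis(methoxymethoxy)-3-[(1Z)-3-oxobut-1-en-1-yl]phenyl]propan-1-one (not isolated; drawn neutral, present as lithium phenoxide and enolate) | COCOc1cc(OCOC)c(/C=C\C(C)=O)c(O)c1C(=O)CC | intermediate
10 | 1-[2-hydroxy-3-[(1Z)-3-hydroxy-3-methylbut-1-en-1-yl]-4,6-bis(methoxymethoxy)phenyl]propan-1-one | COCOc1cc(OCOC)c(/C=C\C(C)(C)O)c(O)c1C(=O)CC | intermediate
11 | 1-[5,7-bis(methoxymethoxy)-2,2-dimethyl-2H-chromen-8-yl]propan-1-one (not isolated) | CCC(=O)c1c(OCOC)cc(OCOC)c2C=CC(C)(C)Oc12 | intermediate
12 | 1-(5,7-dihydroxy-2,2-dimethyl-2H-chromen-8-yl)propan-1-one | CCC(=O)c1c(O)cc(O)c2C=CC(C)(C)Oc12 | intermediate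
13 | 1-(2,4,6-trihydroxyphenyl)propan-1-one | CCC(=O)c1c(O)cc(O)cc1O | starting material
14 | 3,5-dihydroxy-4,4-dimethyl-2-propanoylcyclohexa-2,5-dien-1-one | CCC(=O)C1=C(O)C(C)(C)C(O)=CC1=O | intermediate
15 | 6-[(dimethylamino)methyl]-3,5-dihydroxy-4,4-dimethyl-2-propanoylcyclohexa-2,5-dien-1-one | CCC(=O)C1=C(O)C(C)(C)C(O)=C(CN(C)C)C1=O | intermediate
16 | 3-hydroxy-4,4-dimethyl-6-methylidene-2-propanoylcyclohex-2-ene-1,5-dione (not isolated) | CCC(=O)C1=C(O)C(C)(C)C(=O)C(=C)C1=O | intermediate
17 | 6-[(5,7-dihydroxy-2,2-dimethyl-8-propanoyl-2H-chromen-6-yl)methyl]-3,5-dihydroxy-4,4-dimethyl-2-propanoylcyclohexa-2,5-dien-1-one | CCC(=O)C1=C(O)C(C)(C)C(O)=C(Cc2c(O)c3c(c(C(=O)CC)c2O)OC(C)(C)C=C3)C1=O | target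

## Step count and least certain steps

Total step count: 8. Longest linear sequence: 6 steps (steps 1, 2, 3, 4, 5 and 8, from 1); the ring A branch has 2 steps (6 and 7) before the union.

**Step 4 (key step).** The most likely failures are:
- incomplete masking of the propionyl ketone, leading to methyl addition or aldol chemistry at that carbonyl;
- attack of the amide base on the lactone;
- intramolecular acyl transfer from the enolate carbon to the lactone carbonyl (a Baker–Venkataraman-type process), which the low temperature and the poor trajectory onto the ring-held, in-plane lactone carbonyl should disfavour;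
- conjugate addition at C4;
- stalling after the first addition because the intermediate enolises instead of accepting the second methyl group.

The fallback masks the ketone at the carbinol oxidation level; it sets out from 6 and returns at 10. Luche reduction of 6 (NaBH4, CeCl3·7H2O, MeOH, −20 °C) should reduce only the aryl ketone to the racemic carbinol (±)-8-(1-hydroxypropyl)-5,7-bis(methoxymethoxy)-2H-chromen-2-one F1. Its alkoxide is inert to carbon nucleophiles, so MeLi/CeCl3 in excess, without amide base, should give the triol (±)-2-(1-hydroxypropyl)-6-[(1Z)-3-hydroxy-3-methylbut-1-en-1-yl]-3,5-bis(methoxymethoxy)phenol F2. MnO2 (CH2Cl2, rt) should then oxidise only the benzylic secondary alcohol, which removes the temporary stereocentre and rejoins the route at 10.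

**Step 2.** Acylation may go to C6 or to both free positions, or stop at O-acylation, because the two arene carbons differ only modestly in reactivity. The fallback builds the lactone onto a ring that already carries the ketone; it sets out from 13 and returns at 6. MOMCl/i-Pr2NEt (CH2Cl2, 0 °C) should cap the para and one ortho hydroxyl and leave the chelated one, giving 1-[2-hydroxy-4,6-bis(methoxymethoxy)phenyl]propan-1-one F3. Esterification with propiolic acid (DCC, CH2Cl2, 0 °C) should give 3,5-bis(methoxymethoxy)-2-propanoylphenyl prop-2-ynoate F4. Hydroarylation catalysed by monovalent gold (Ph3PAuNTf2, ClCH2CH2Cl, 40 °C) can close only at the single free ortho carbon and should give 6.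

**Step 5.** Loss of the O5 MOM group before ring closure would erode the oxygen selectivity. During deprotection, acid may also add methanol or water across the chromene olefin, or open and reclose ring C on the other oxygen. The fallback uses ethers that are removed without acid; it sets out from 5 and returns at 12. Allyl bromide/K2CO3 (DMF, 50 °C) should give 8-propanoyl-5,7-bis(prop-2-en-1-yloxy)-2H-chromen-2-one F5. The conditions of step 4 should then give 1-[2-hydroxy-3-[(1Z)-3-hydroxy-3-methylbut-1-en-1-yl]-4,6-bis(prop-2-en-1-yloxy)phenyl]propan-1-one F6, and PPTS should close it to 1-[2,2-dimethyl-5,7-bis(prop-2-en-1-yloxy)-2H-chromen-8-yl]propan-1-one F7. Zerovalent palladium, Pd(PPh3)4, with morpholine (THF, rt) should remove both allyl groups under neutral conditions and give 12.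

**Step 6.** Under-, over- and misplaced methylation (second methyl on the other ring carbon or on oxygen) would lower the recovery and complicate separation. The fallback builds ring A from acyclic material; it sets out from 4 and returns at 14. Crossed Claisen condensation of acetone with dimethyl 2,2-dimethylmalonate (LiN(i-Pr)2, THF, −78 °C) should give methyl 2,2-dimethyl-3,5-dioxohexanoate F8. Dieckmann closure of its dianion (LiN(i-Pr)2 or NaOMe) should give 3,5-dihydroxy-4,4-dimethylcyclohexa-2,5-dien-1-one (filicinic acid) F9. C-Acylation of F9 with one equivalent of 4 (AlCl3, PhNO2) should give 14 with the methyl groups placed unambiguously.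

**Step 8.** The bridge may scramble through reversible retro-Michael and retro-Mannich steps (giving symmetrical dimers), the methylene trione may self-condense, and a phenol may cyclise onto ring A with loss of water. The fallback swaps the roles of the partners; it sets out from 12 and returns at 17. A Mannich reaction of 12 (CH2O, Me2NH, EtOH) at its single free arene carbon should give 1-[6-[(dimethylamino)methyl]-5,7-dihydroxy-2,2-dimethyl-2H-chromen-8-yl]propan-1-one F10. Warmed with the sodium salt of 14 (NaH, THF/dioxane), F10 should lose dimethylamine to an ortho-quinone methide that is captured by the free ring carbon of 14, giving 17.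

## Further compounds

F1 | step 4 | (±)-8-(1-hydroxypropyl)-5,7-bis(methoxymethoxy)-2H-chromen-2-one | CCC(O)c1c(OCOC)cc(OCOC)c2C=CC(=O)Oc12
F2 | step 4 | (±)-2-(1-hydroxypropyl)-6-[(1Z)-3-hydroxy-3-methylbut-1-en-1-yl]-3,5-bis(methoxymethoxy)phenol | COCOc1cc(OCOC)c(/C=C\C(C)(C)O)c(O)c1C(O)CC
F3 | step 2 | 1-[2-hydroxy-4,6-bis(methoxymethoxy)phenyl]propan-1-one | CCC(=O)c1c(O)cc(OCOC)cc1OCOC
F4 | step 2 | 3,5-bis(methoxymethoxy)-2-propanoylphenyl prop-2-ynoate | CCC(=O)c1c(OC(=O)C#C)cc(OCOC)cc1OCOC
F5 | step 5 | 8-propanoyl-5,7-bis(prop-2-en-1-yloxy)-2H-chromen-2-one | C=CCOc1cc(OCC=C)c2C=CC(=O)Oc2c1C(=O)CC
F6 | step 5 | 1-[2-hydroxy-3-[(1Z)-3-hydroxy-3-methylbut-1-en-1-yl]-4,6-bis(prop-2-en-1-yloxy)phenyl]propan-1-one | C=CCOc1cc(OCC=C)c(/C=C\C(C)(C)O)c(O)c1C(=O)CC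
F7 | step 5 | 1-[2,2-dimethyl-5,7-bis(prop-2-en-1-yloxy)-2H-chromen-8-yl]propan-1-one | CCC(=O)c1c(OCC=C)cc(OCC=C)c2C=CC(C)(C)Oc12
F8 | step 6 | methyl 2,2-dimethyl-3,5-dioxohexanoate | COC(=O)C(C)(C)C(=O)CC(C)=O
F9 | step 6 | 3,5-dihydroxy-4,4-dimethylcyclohexa-2,5-dien-1-one (filicinic acid) | CC1(C)C(O)=CC(=O)C=C1O
F10 | step 8 | 1-[6-[(dimethylamino)methyl]-5,7-dihydroxy-2,2-dimethyl-2H-chromen-8-yl]propan-1-one | CCC(=O)c1c(O)c(CN(C)C)c(O)c2C=CC(C)(C)Oc12
A1 | alternative 1 | (±)-3-ethoxy-4-(3-methylbut-2-en-1-yl)cyclobut-2-en-1-one | CCOC1=CC(=O)C1CC=C(C)C
A2 | alternative 1 | ethoxyethyne | CCOC#C
A3 | alternative 1 | 3,5-diethoxy-2-(3-methylbut-2-en-1-yl)phenol | CCOc1cc(O)c(CC=C(C)C)c(OCC)c1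
A4 | alternative 2 | methyl 4-{[5,7-bis(methoxymethoxy)-2,2-dimethyl-2H-chromen-6-yl]methyl}-2,2-dimethyl-3,5,7-trioxononanoate (racemic, enolisable) | CCC(=O)CC(=O)C(Cc1c(OCOC)c2C=CC(C)(C)Oc2cc1OCOC)C(=O)C(C)(C)C(=O)OC
A5 | alternative 2 | 6-{[5,7-bis(methoxymethoxy)-2,2-dimethyl-2H-chromen-6-yl]methyl}-3,5-dihydroxy-4,4-dimethyl-2-propanoylcyclohexa-2,5-dien-1-one | CCC(=O)C1=C(O)C(C)(C)C(O)=C(Cc2c(OCOC)c3C=CC(C)(C)Oc3cc2OCOC)C1=O
A6 | alternative 3 | 1-[2,4-dihydroxy-6-(2-methylbut-3-yn-2-yloxy)phenyl]propan-1-one | CCC(=O)c1c(O)cc(O)cc1OC(C)(C)C#C
A7 | alternative 3 | 1-(5,7-dihydroxy-2,2-dimethyl-2H-chromen-8-yl)propan-1-one (identical with 12) | CCC(=O)c1c(O)cc(O)c2C=CC(C)(C)Oc12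
A8 | alternative 3 | 1-(5,7-dihydroxy-2,2-dimethyl-2H-chromen-6-yl)propan-1-one | CCC(=O)c1c(O)cc2OC(C)(C)C=Cc2c1O
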